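**Plan**

1. Numbering follows the target dienone: C1 = C=O, C2 and C6 = C–Me, C3 carries the side chain, C4 is the quaternary carbon, C5 = CH. Cuts, in order: the C3–alkenyl bond (alkenylmetal plus vinylogous ester, with carbonyl transposition); the ring bond C1–C6; the two C4–acyl bonds, back to the 6-methyl group of a 2-methoxy-4-pyranone.
2. Enabling feature: with C3 and C5 both as ketones and a thioester on C6, the units C3–C2–C1 and C5–C6–(C=O) are two identical 2-methyl-3-oxothioester arms on C4. C4 of the open-chain precursor is therefore prochiral, and the C1–C6 closure itself can create the only ring stereocentre.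
3. Forward order: pyranone ring (steps 1–3); both arms built on its 6-methyl carbon (4–7); carbocycle by a desymmetrizing thioester Claisen (Dieckmann) closure (8); the helpers are then removed, the C5 oxygen as water and the C6 thioester as CO2, leaving C5=C6 (9–11); the side chain (12–16) is joined last (17) and its ketone is formed in the final step (18).
4. Stereochemistry: C4 from catalyst-controlled choice of the nucleophilic arm in step 8; the side-chain methyl centre from (R)-but-3-yn-2-ol by chirality transfer (13); the E alkene from syn-hydrozirconation (16).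

Key step: step 8

Remark: Pyr = 6-methoxy-3,5-dimethyl-4-oxo-4H-pyran-2-yl. Compounds 13–17 are written as one enol tautomer of the 1,3-dione. C6 (13–16) and C5 (14–16) are left unassigned because both become sp2 in step 11.

Remark: the sense of induction of the nickel catalyst in step 8 cannot be derived with certainty. The ligand enantiomer taken is the one that proves to favour the required arm.

Step 1
Reactants: 1 methyl 2-methyl-3-oxopentanoate; 2 N-methoxy-N-methylacetamide
Product: 3 methyl 2,4-dimethyl-3,5-dioxohexanoate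
Conditions: NaH (1.1 equiv), THF, 0 °C; n-BuLi (1.05 equiv), 0 °C; then 2, 0 °C to rt; aqueous HCl
Reagents that add atoms: none
Why: The dianion of the 3-oxo ester reacts at its more basic terminal carbanion, and the amide acylates it only once because the chelated tetrahedral adduct survives until work-up (dianion γ-acylation, Weinreb ketone synthesis).

Step 2
Reactants: 3 methyl 2,4-dimethyl-3,5-dioxohexanoate
Product: 4 4-hydroxy-3,5,6-trimethyl-2H-pyran-2-one
Conditions: DBU (1.2 equiv), toluene, reflux
Reagents that add atoms: none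
Why: The enol oxygen of the terminal ketone adds to the ester and methanol is lost, the usual base-mediated lactonization of 3,5-dioxo esters to 4-hydroxy-2-pyranones.

Step 3
Reactants: 4 4-hydroxy-3,5,6-trimethyl-2H-pyran-2-one
Product: 5 2-methoxy-3,5,6-trimethyl-4H-pyran-4-one
Conditions: MeOTf (1.1 equiv), CH2Cl2, rt; then aqueous NaHCO3
Reagents that add atoms: methyl trifluoromethanesulfonate COS(=O)(=O)C(F)(F)F
Why: The hard methylating agent should attack the lactone carbonyl oxygen of the neutral hydroxypyranone, and loss of the hydroxyl proton from the pyrylium ion then gives the 2-methoxy-4-pyranone rather than the 4-methoxy-2-pyranone (regioselective O-methylation).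

Step 4
Reactants: 5 2-methoxy-3,5,6-trimethyl-4H-pyran-4-one; 6 N-methoxy-N-methylpropanamide
Product: 7 1-Pyr-butan-2-one
Conditions: LiN(SiMe3)2 (1.1 equiv), THF, −78 °C; then 6, −78 to 0 °C; aqueous NH4Cl
Reagents that add atoms: none
Why: Only the 6-methyl group is vinylogous to the pyranone carbonyl, so it is deprotonated selectively and the carbanion is acylated once by the Weinreb amide.

Step 5
Reactants: 7 1-Pyr-butan-2-one; 8 propanoyl chloride
Product: 9 4-Pyr-heptane-3,5-dione
Conditions: MgCl2 (1.2 equiv), Et3N (2.5 equiv), 8 (1.1 equiv), MeCN, 0 °C to rt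
Reagents that add atoms: none
Why: Magnesium-assisted soft enolization occurs only at the doubly activated methylene, and the magnesium enolate is acylated on carbon (C-acylation of an active methylene compound).

Step 6
Reactants: 9 4-Pyr-heptane-3,5-dione
Product: 10 4-methyl-4-Pyr-heptane-3,5-dione
Conditions: MeI (1.5 equiv), K2CO3 (2 equiv), acetone, rt
Reagents that add atoms: iodomethane CI
Why: The soft electrophile alkylates the stabilized enolate of the 2-substituted 1,3-diketone on carbon, which creates the future C4 as a prochiral quaternary carbon with two identical propanoyl arms.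

Step 7
Reactants: 10 4-methyl-4-Pyr-heptane-3,5-dione; 11 S,S-dimethyl dithiocarbonate
Product: 12 S,S'-dimethyl 2,4,6-trimethyl-3,5-dioxo-4-Pyr-heptanebis(thioate)
Conditions: NaH (4.4 equiv), 11 (2.4 equiv), DME, 0 °C to rt; then AcOH, 0 °C
Reagents that add atoms: none
Why: Each ethyl ketone can enolize only away from the quaternary carbon and the sodium enolates are thiocarboxylated on carbon (Claisen-type acylation with a dithiocarbonate); both arms then rest as unreactive 3-oxothioester enolates until the cold acidic quench, which should prevent premature cyclization.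

Step 8
Reactants: 12 S,S'-dimethyl 2,4,6-trimethyl-3,5-dioxo-4-Pyr-heptanebis(thioate)
Product: 13 S-methyl (5R)-2-hydroxy-1,3,5-trimethyl-4,6-dioxo-5-Pyr-cyclohex-2-ene-1-carbothioate
Conditions: Ni(ClO4)2·6H2O (10 mol %), 4,6-dibenzofurandiyl-2,2'-bis(4-phenyloxazoline) (DBFOX/Ph, 11 mol %, the antipode that gives the (5R) product), 2,6-lutidine (1.0 equiv), CH2Cl2, −20 °C to rt
Reagents that add atoms: none
Why: Proposed new method: the divalent nickel–DBFOX complex should bind one 2-methyl-3-oxothioester arm of 12 as a chelated enolate (2,6-lutidine is basic enough only for the metal-bound arm, so no uncatalysed racemic path is expected); the enolate carbon C6 then adds to the thioester carbonyl C1 of the other arm, methanethiolate leaves, and the new 1,3-dione rests as its enol, which drives the equilibrium. The closest known reactions are the Dieckmann and Claisen condensations of thioesters under magnesium-mediated soft enolization and the enantioselective α-functionalization of 2-substituted 3-oxo esters as nickel–DBFOX or copper–bis(oxazoline) enolates; the nickel system is chosen because it tolerates thiols. The carbocycle closes in the 6-(enolendo)-exo-trig mode. C4 becomes stereogenic because the two arms are enantiotopic, so its configuration is fixed by which arm the chiral complex turns into the nucleophile, the second arm being held through its carbonyl at the remaining coordination site on one face of the enolate; the same facial shielding sets C6, which is erased in step 11. The step needs arm selection, C- rather than O-acylation, and attack on the thioester rather than on the C3 ketone: the arms differ only in their fit to the catalyst (products from the wrong arm are diastereomers of 13 when C6 is uniform and can be removed), chelation of both enolate oxygens secures C-acylation, and the quaternary C4 between the arms allows only the six-membered closure onto C1, since the ketone would give a four-membered ring. The weak base leaves the liberated thiol un-ionized, so the ring should not be reopened.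

Step 9
Reactants: 13 S-methyl (5R)-2-hydroxy-1,3,5-trimethyl-4,6-dioxo-5-Pyr-cyclohex-2-ene-1-carbothioate
Product: 14 S-methyl (5R)-2,6-dihydroxy-1,3,5-trimethyl-4-oxo-5-Pyr-cyclohex-2-ene-1-carbothioate
Conditions: NaBH4 (2 equiv), CeCl3·7H2O (1 equiv), MeOH/THF, −40 to 0 °C
Reagents that add atoms: none
Why: The enolized 1,3-dione is deprotonated and inert, and the thioester and pyranone are not reduced at low temperature, so the small cerium-activated hydride should add only to the C5 ketone (Luche reduction); the protic medium protonates the alkoxide at once, which checks retro-aldol opening, and either C5 epimer serves.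

Step 10
Reactants: 14 S-methyl (5R)-2,6-dihydroxy-1,3,5-trimethyl-4-oxo-5-Pyr-cyclohex-2-ene-1-carbothioate
Product: 16 (6R)-3,5-dihydroxy-2,4,6-trimethyl-6-Pyr-cyclohex-2-en-1-one, via β-keto acid 15 (not isolated)
Conditions: AgOCOCF3 (2.2 equiv), THF/H2O (4:1), rt to 40 °C
Reagents that add atoms: none
Why: The thiophilic silver salt activates the thioester for hydrolysis, and the acid, which is β to the C1 carbonyl, should decarboxylate spontaneously, so the activating group leaves as CO2 under neutral conditions (silver-assisted thioester hydrolysis, 3-oxo acid decarboxylation).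

Step 11
Reactants: 16 (6R)-3,5-dihydroxy-2,4,6-trimethyl-6-Pyr-cyclohex-2-en-1-one
Product: 18 (6R)-3-methoxy-2,4,6-trimethyl-6-Pyr-cyclohexa-2,4-dien-1-one, via enol 17 (not isolated)
Conditions: TsOH·H2O (10 mol %), MeOH, 3 Å molecular sieves, 50 °C
Reagents that add atoms: methanol CO
Why: Acid-catalysed loss of the C5 hydroxyl through the dienol gives the C5=C6 alkene whatever the configurations at C5 and C6 (stereoconvergent β-elimination), and the enolized dione is etherified at the oxygen remote from the quaternary carbon, the less hindered and linearly conjugated isomer (thermodynamic enol ether formation), which leaves the C3 carbonyl free for step 17.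

Step 12
Reactants: 19 (R)-but-3-yn-2-ol
Product: 20 (R)-but-3-yn-2-yl methanesulfonate
Conditions: MsCl (1.2 equiv), Et3N (1.5 equiv), CH2Cl2, −78 to 0 °C
Reagents that add atoms: methanesulfonyl chloride CS(=O)(=O)Cl
Why: Sulfonylation on oxygen leaves the stereocentre untouched.

Step 13
Reactants: 20 (R)-but-3-yn-2-yl methanesulfonate; 21 propanal
Product: 22 (3R,4S)-4-methylhex-5-yn-3-ol
Conditions: Pd(OAc)2 (5 mol %), PPh3 (5 mol %), Et2Zn (3 equiv), THF, −78 to −20 °C; aqueous NH4Cl
Reagents that add atoms: none
Why: Zerovalent palladium displaces the mesylate in an anti SN2' sense, transmetalation gives a configurationally defined allenylzinc, and its addition to the aldehyde through a cyclic transition state should give the anti homopropargylic alcohol; the net inversion at the former carbinol carbon sets the methyl-bearing centre as S (palladium-catalysed, zinc-mediated propargylation).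

Step 14
Reactants: 22 (3R,4S)-4-methylhex-5-yn-3-ol
Product: 23 triethyl{[(3R,4S)-4-methylhex-5-yn-3-yl]oxy}silane
Conditions: Et3SiCl (1.2 equiv), imidazole (2 equiv), DMF, 0 °C to rt
Reagents that add atoms: chlorotriethylsilane CC[Si](CC)(CC)Cl
Why: Routine silylation; the triethylsilyl ether should survive the organometallic steps and is cleaved by the acid of step 17.

Step 15
Reactants: 23 triethyl{[(3R,4S)-4-methylhex-5-yn-3-yl]oxy}silane
Product: 24 triethyl{[(3R,4S)-4-methylhept-5-yn-3-yl]oxy}silane
Conditions: n-BuLi (1.1 equiv), THF, −78 °C; MeI (1.5 equiv), −78 °C to rt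
Reagents that add atoms: iodomethane CI
Why: Alkylation of the lithium acetylide; the propargylic stereocentre is not deprotonated.

Step 16
Reactants: 24 triethyl{[(3R,4S)-4-methylhept-5-yn-3-yl]oxy}silane
Product: 26 triethyl{[(3R,4S,5E)-6-iodo-4-methylhept-5-en-3-yl]oxy}silane, via alkenylzirconocene 25 (not isolated)
Conditions: Cp2Zr(H)Cl (2.5 equiv), THF, 50 °C; then I2, 0 °C
Reagents that add atoms: iodine II
Why: syn-Hydrozirconation under equilibrating conditions places zirconium on the less hindered, methyl-bearing alkyne carbon, and iododemetalation with retention gives the E iodide with the geometry of the target alkene.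

Step 17
Reactants: 26 triethyl{[(3R,4S,5E)-6-iodo-4-methylhept-5-en-3-yl]oxy}silane; 18 (6R)-3-methoxy-2,4,6-trimethyl-6-Pyr-cyclohexa-2,4-dien-1-one
Product: 30 (4S)-3-[(2E,4S,5R)-5-hydroxy-4-methylhept-2-en-2-yl]-2,4,6-trimethyl-4-Pyr-cyclohexa-2,5-dien-1-one, via alkenyllithium 27 (not isolated), via tertiary carbinol 28 (not isolated), via silyl ether 29 (not isolated)
Conditions: 26, t-BuLi (2.0 equiv), Et2O, −78 °C; anhydrous CeCl3, THF, −78 °C; then 18, −78 to 0 °C; then 1 M HCl, THF, rt
Reagents that add atoms: none
Why: Iodine–lithium exchange keeps the alkene geometry, the weakly basic organocerium reagent should add 1,2 to the ketone next to the quaternary carbon, and aqueous acid ionizes the tertiary carbinol, hydrolyses the enol ether with loss of methanol to the transposed cross-conjugated dienone (Stork–Danheiser sequence) and removes the silyl group; C4 is not touched.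

Step 18
Reactants: 30 (4S)-3-[(2E,4S,5R)-5-hydroxy-4-methylhept-2-en-2-yl]-2,4,6-trimethyl-4-Pyr-cyclohexa-2,5-dien-1-one
Product: 31 (4S)-2,4,6-trimethyl-3-[(2E,4S)-4-methyl-5-oxohept-2-en-2-yl]-4-Pyr-cyclohexa-2,5-dien-1-one (target)
Conditions: Dess–Martin periodinane (1.5 equiv), NaHCO3, CH2Cl2, 0 °C to rt; chromatography on buffered silica
Reagents that add atoms: none
Why: Buffered, non-basic oxidation of the secondary alcohol forms the ethyl ketone last, so the epimerizable α-methyl centre of the β,γ-unsaturated ketone is never exposed to acid or base (Dess–Martin oxidation).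

**Compound list**

1 | methyl 2-methyl-3-oxopentanoate | CCC(=O)C(C)C(=O)OC | starting material
2 | N-methoxy-N-methylacetamide | CC(=O)N(C)OC | starting material
3 | methyl 2,4-dimethyl-3,5-dioxohexanoate | CC(=O)C(C)C(=O)C(C)C(=O)OC | intermediate
4 | 4-hydroxy-3,5,6-trimethyl-2H-pyran-2-one | Cc1oc(=O)c(C)c(O)c1C | intermediate
5 | 2-methoxy-3,5,6-trimethyl-4H-pyran-4-one | Cc1oc(OC)c(C)c(=O)c1C | intermediate
6 | N-methoxy-N-methylpropanamide | CCC(=O)N(C)OC | starting material
7 | 1-(6-methoxy-3,5-dimethyl-4-oxo-4H-pyran-2-yl)butan-2-one | CCC(=O)Cc1oc(OC)c(C)c(=O)c1C | intermediate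
8 | propanoyl chloride | CCC(=O)Cl | starting material
9 | 4-(6-methoxy-3,5-dimethyl-4-oxo-4H-pyran-2-yl)heptane-3,5-dione (largely enolized) | CCC(=O)C(C(=O)CC)c1oc(OC)c(C)c(=O)c1C | intermediate
10 | 4-(6-methoxy-3,5-dimethyl-4-oxo-4H-pyran-2-yl)-4-methylheptane-3,5-dione | CCC(=O)C(C)(C(=O)CC)c1oc(OC)c(C)c(=O)c1C | intermediate
11 | S,S-dimethyl dithiocarbonate | CSC(=O)SC | starting material
12 | S,S'-dimethyl 4-(6-methoxy-3,5-dimethyl-4-oxo-4H-pyran-2-yl)-2,4,6-trimethyl-3,5-dioxoheptanebis(thioate) (mixture of epimers at the two CH(Me) carbons) | CSC(=O)C(C)C(=O)C(C)(C(=O)C(C)C(=O)SC)c1oc(OC)c(C)c(=O)c1C | intermediate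
13 | S-methyl (5R)-2-hydroxy-5-(6-methoxy-3,5-dimethyl-4-oxo-4H-pyran-2-yl)-1,3,5-trimethyl-4,6-dioxocyclohex-2-ene-1-carbothioate (locant 1 unassigned) | O=C1C(C)=C(O)C(C)(C(=O)SC)C(=O)[C@]1(C)c1oc(OC)c(C)c(=O)c1C | intermediate
14 | S-methyl (5R)-2,6-dihydroxy-5-(6-methoxy-3,5-dimethyl-4-oxo-4H-pyran-2-yl)-1,3,5-trimethyl-4-oxocyclohex-2-ene-1-carbothioate (locants 1 and 6 unassigned) | O=C1C(C)=C(O)C(C)(C(=O)SC)C(O)[C@]1(C)c1oc(OC)c(C)c(=O)c1C | intermediate
15 | (5R)-2,6-dihydroxy-5-(6-methoxy-3,5-dimethyl-4-oxo-4H-pyran-2-yl)-1,3,5-trimethyl-4-oxocyclohex-2-ene-1-carboxylic acid | O=C1C(C)=C(O)C(C)(C(=O)O)C(O)[C@]1(C)c1oc(OC)c(C)c(=O)c1C | intermediate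
16 | (6R)-3,5-dihydroxy-6-(6-methoxy-3,5-dimethyl-4-oxo-4H-pyran-2-yl)-2,4,6-trimethylcyclohex-2-en-1-one (locants 4 and 5 unassigned) | O=C1C(C)=C(O)C(C)C(O)[C@]1(C)c1oc(OC)c(C)c(=O)c1C | intermediate
17 | (6R)-3-hydroxy-6-(6-methoxy-3,5-dimethyl-4-oxo-4H-pyran-2-yl)-2,4,6-trimethylcyclohexa-2,4-dien-1-one | O=C1C(C)=C(O)C(C)=C[C@]1(C)c1oc(OC)c(C)c(=O)c1C | intermediate
18 | (6R)-3-methoxy-6-(6-methoxy-3,5-dimethyl-4-oxo-4H-pyran-2-yl)-2,4,6-trimethylcyclohexa-2,4-dien-1-one | O=C1C(C)=C(OC)C(C)=C[C@]1(C)c1oc(OC)c(C)c(=O)c1C | intermediate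
19 | (R)-but-3-yn-2-ol | C[C@@H](O)C#C | starting material
20 | (R)-but-3-yn-2-yl methanesulfonate | C[C@@H](OS(C)(=O)=O)C#C | intermediate
21 | propanal | CCC=O | starting material
22 | (3R,4S)-4-methylhex-5-yn-3-ol | CC[C@@H](O)[C@@H](C)C#C | intermediate
23 | triethyl{[(3R,4S)-4-methylhex-5-yn-3-yl]oxy}silane | CC[C@@H](O[Si](CC)(CC)CC)[C@@H](C)C#C | intermediate
24 | triethyl{[(3R,4S)-4-methylhept-5-yn-3-yl]oxy}silane | CC[C@@H](O[Si](CC)(CC)CC)[C@@H](C)C#CC | intermediate
25 | chlorobis(cyclopentadienyl)[(2E,4S,5R)-4-methyl-5-(triethylsilyloxy)hept-2-en-2-yl]zirconium | CC[C@@H](O[Si](CC)(CC)CC)[C@@H](C)/C=C(\C)[Zr](Cl)(C1C=CC=C1)C1C=CC=C1 | intermediate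
26 | triethyl{[(3R,4S,5E)-6-iodo-4-methylhept-5-en-3-yl]oxy}silane | CC[C@@H](O[Si](CC)(CC)CC)[C@@H](C)/C=C(\C)I | intermediate
27 | alkenyllithium from 26 (lithium in place of iodine, geometry retained) | CC[C@@H](O[Si](CC)(CC)CC)[C@@H](C)/C=C(\C)[Li] | intermediate
28 | (6S)-3-methoxy-6-(6-methoxy-3,5-dimethyl-4-oxo-4H-pyran-2-yl)-2,4,6-trimethyl-1-[(2E,4S,5R)-4-methyl-5-(triethylsilyloxy)hept-2-en-2-yl]cyclohexa-2,4-dien-1-ol (locant 1 unassigned) | CC[C@@H](O[Si](CC)(CC)CC)[C@@H](C)/C=C(\C)C1(O)C(C)=C(OC)C(C)=C[C@]1(C)c1oc(OC)c(C)c(=O)c1C | intermediate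
29 | (4S)-4-(6-methoxy-3,5-dimethyl-4-oxo-4H-pyran-2-yl)-2,4,6-trimethyl-3-[(2E,4S,5R)-4-methyl-5-(triethylsilyloxy)hept-2-en-2-yl]cyclohexa-2,5-dien-1-one | CC[C@@H](O[Si](CC)(CC)CC)[C@@H](C)/C=C(\C)C1=C(C)C(=O)C(C)=C[C@]1(C)c1oc(OC)c(C)c(=O)c1C | intermediate
30 | (4S)-3-[(2E,4S,5R)-5-hydroxy-4-methylhept-2-en-2-yl]-4-(6-methoxy-3,5-dimethyl-4-oxo-4H-pyran-2-yl)-2,4,6-trimethylcyclohexa-2,5-dien-1-one | CC[C@@H](O)[C@@H](C)/C=C(\C)C1=C(C)C(=O)C(C)=C[C@]1(C)c1oc(OC)c(C)c(=O)c1C | intermediate
31 | (4S)-4-(6-methoxy-3,5-dimethyl-4-oxo-4H-pyran-2-yl)-2,4,6-trimethyl-3-[(2E,4S)-4-methyl-5-oxohept-2-en-2-yl]cyclohexa-2,5-dien-1-one | CCC(=O)[C@@H](C)/C=C(\C)C1=C(C)C(=O)C(C)=C[C@]1(C)c1oc(OC)c(C)c(=O)c1C | target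

**Step count and risks**

Total step count: 18. Longest linear sequence: 13 steps (1–11, 17, 18); the side chain takes steps 12–16.

Steps most likely to fail:

1. Step 8. The catalyst may discriminate poorly between the two enantiotopic arms, or may not turn over because the acidic product holds the nickel. Fallback, setting out from 12 and returning at 13: 12 is cyclized without a chiral ligand by soft enolization (MgBr2·OEt2, i-Pr2NEt, CH2Cl2), a known thioester Claisen–Dieckmann closure, to give the racemic S-methyl 2-hydroxy-1,3,5-trimethyl-4,6-dioxo-5-Pyr-cyclohex-2-ene-1-carbothioate F1. This is resolved by preparative chromatography on a chiral stationary phase to return 13.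

2. Step 17. 1,2-Addition at the hindered carbonyl next to the quaternary carbon may be slow, so that enolization of the dienone or attack on the pyranone competes. Fallback, setting out from 18 and 26 and returning at 29 and then 30: the polarity at C3 is reversed. Oxalyl chloride (cat. DMF, CH2Cl2) activates the carbonyl oxygen of 18, chloride enters at that carbon and the methyl ether is cleaved, which should give (4R)-3-chloro-2,4,6-trimethyl-4-Pyr-cyclohexa-2,5-dien-1-one F2. Alkenyllithium 27, made from 26 as before, is quenched with Bu3SnCl to give tributyl[(2E,4S,5R)-4-methyl-5-(triethylsilyloxy)hept-2-en-2-yl]stannane F3. Stille coupling of F2 and F3 (Pd2(dba)3, AsPh3, CuI, NMP) should give 29, which 1 M HCl in THF converts into 30.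

3. Step 7. The second C-acylation may stay incomplete, and the thiolate set free may fragment the 2,2-diacyl unit (retro-Claisen). Fallback, setting out from 10 and returning at 12: 10 is converted with Me3SiOTf and Et3N into 4-methyl-4-Pyr-3,5-bis(trimethylsilyloxy)hepta-2,5-diene F4. This is acylated on both enol carbons with S-methyl chlorothioformate and ZnCl2 (Mukaiyama-type C-acylation of silyl enol ethers) to return 12 without base or free thiolate.

Further compounds
F1 | step 8 | racemic S-methyl 2-hydroxy-5-(6-methoxy-3,5-dimethyl-4-oxo-4H-pyran-2-yl)-1,3,5-trimethyl-4,6-dioxocyclohex-2-ene-1-carbothioate | O=C1C(C)=C(O)C(C)(C(=O)SC)C(=O)C1(C)c1oc(OC)c(C)c(=O)c1C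
F2 | step 17 | (4R)-3-chloro-4-(6-methoxy-3,5-dimethyl-4-oxo-4H-pyran-2-yl)-2,4,6-trimethylcyclohexa-2,5-dien-1-one | ClC1=C(C)C(=O)C(C)=C[C@]1(C)c1oc(OC)c(C)c(=O)c1C
F3 | step 17 | tributyl[(2E,4S,5R)-4-methyl-5-(triethylsilyloxy)hept-2-en-2-yl]stannane | CC[C@@H](O[Si](CC)(CC)CC)[C@@H](C)/C=C(\C)[Sn](CCCC)(CCCC)CCCC
F4 | step 7 | 4-(6-methoxy-3,5-dimethyl-4-oxo-4H-pyran-2-yl)-4-methyl-3,5-bis(trimethylsilyloxy)hepta-2,5-diene | CC=C(O[Si](C)(C)C)C(C)(C(=CC)O[Si](C)(C)C)c1oc(OC)c(C)c(=O)c1C
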